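## The problem

The target (19) is an unsymmetrical bichalcone. Two 2'-hydroxychalcone units are joined by a diaryl ether that runs from C5 of ring A (acyl at C1, hydroxyl at C2, methoxy at C4) to C4 of ring C (acyl at C1, hydroxyl at C2). Each of these rings carries an (E)-3-(4-hydroxyphenyl)propenoyl arm; the 4-hydroxyphenyl ring of the ring A arm is called ring B here and that of the ring C arm ring D. There is no stereocentre, so nothing in the molecule can relay stereochemical information. The only stereochemical elements are the two E-alkenes, which are the thermodynamic isomers and need only be made E-selectively and then kept from reversible conjugate addition. The hard part is the ether: it links two electron-rich, heavily oxygenated rings, its ring A carbon is flanked by the methoxy group, and a late C–O coupling would have to tell five phenolic oxygens apart. The fragile groups are these: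
- the 2'-hydroxychalcones, which are Michael acceptors that can close to flavanones or cleave by retro-aldol reaction under forcing acid or base;
- ring A, which is hydroquinone-like and easily oxidised once its phenols are free;
- the single methyl ether, which must survive the unmasking of four phenols, so strong Lewis acids are excluded, as is hydrogenolysis because of the enones.

The enabling feature is the pattern of ring C: acyl at C1, hydroxyl at C2, ether oxygen at C4, hydrogen at C3, C5 and C6. This is the aromatised adduct of a 1,1-dioxygenated 3-oxybutadiene (C2 to C5) and a terminal ynone (C6 and C1). The C4 oxygen can therefore enter as the enol ether oxygen of an acyclic diene that is attached to ring A before ring C exists.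

## Retrosynthesis

**19 to 18.** The last operation cuts only the O–CH2 bonds of three methoxymethyl (MOM) ethers, on ring B, ring D and C2 of ring A. MOM is preferred to benzyl (hydrogenolysis would reduce the enones) and to silyl ethers (which would not survive the hydroxide used for the condensation). It is stable to amide base, Grignard reagent and hydroxide and is removed by dilute protic acid, which leaves the methyl ether and the diaryl ether alone. The ring C hydroxyl is left free in 18 because the key step delivers it free and chelated to its ketone.

**18 to 17 and 2.** The Cα=Cβ bond of the ring A enone is cut by a Claisen–Schmidt disconnection, giving the ring A methyl ketone 17 and aldehyde 2. Only this arm is cut here, because the ring C arm is best carried in on the dienophile of the key step, whereas an enone on ring A would not survive the strong base needed to make the diene. The forward reaction must condense one methyl ketone in the presence of an existing chalcone. Because the two arms carry the same aryl group, any retro-aldol exchange is degenerate.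

**17 to 14 and 7.** This is the key cut: the ring C bonds C1–C2 and C5–C6, opening ring C to the 3-aryloxy vinylketene silyl acetal 14 and the enynone 7. The competing cut of the aryl–O bond would need a coupling between two finished, electron-rich arenes bearing free or protected phenols. Here the ether oxygen is already in place on an sp2 carbon of an acyclic precursor, and ring C is formed around it. The forward reaction must give one regiochemistry (acyl next to the new hydroxyl), must choose the alkyne of 7 over its alkene, and must aromatise with the C2 oxygen left as a hydroxyl.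

**14 to 13.** Two O–Si bonds are cut: that of the ketene acetal and that of a silyl enol ether on ring A. The ring A acetyl group must be masked while the ester is deprotonated. A dioxolane ketal was weighed for this and rejected for three reasons:
- the ketone is a vinylogous ester (para methoxy, ortho alkoxy) that ketalises reluctantly;
- the acid needed would attack the MOM ether and the β-aryloxy enoate;
- a temporary block on the C5 phenol plus ketal formation and removal would cost several steps.

Enolising the ketone in the same operation that forms the diene, and letting the acidic work-up of the cycloaddition return the acetyl group, costs no step. The forward reaction is a double kinetic deprotonation with in-situ silylation.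

**13 to 12 to 10 and 11.** The O–C(vinyl) bond is cut by a conjugate-addition disconnection to the dihydroxy ketone 10 and the alkynoate 11; the C2 phenol is then protected. The order matters: the C5 phenol is free and nucleophilic while the C2 phenol is locked in a hydrogen bond to the acetyl group, so the addition can be run on 10 without any protecting group. The forward reactions must be selective for the C5 oxygen and give the E-enoate, whose methyl group lies syn to the ester, as needed for the γ-deprotonation.

**10 to 8.** The C5–O bond of ring A is cut back to paeonol (8), whose single free position para to the phenol is C5. The forward reaction is a para-selective persulfate hydroxylation.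

**7 to 6 to 4 and 5; 4 to 2 and 3; 2 to 1.** The ynone comes from the propargylic alcohol 6 by oxidation; the C–C bond between the carbinol carbon and the alkyne is cut to enal 4 and the acetylide 5. The enal is cut at its C=C bond to aldehyde 2 and the formyl ylide 3, and 2 comes from 4-hydroxybenzaldehyde (1). Aldehyde 2 therefore serves twice, as the source of ring D here and of ring B in the condensation with 17.

## Roads not taken

**Alternative 1: ketone-directed double ortho C–H hydroxylation.** The cut is at the two C2–O bonds of ring A and ring C. The forward step treats the diaryl ether diketone A1 with Pd(O2CCF3)2 and K2S2O8 in CF3CO2H. Each acetyl group directs palladation by divalent palladium to an ortho C–H bond, and oxidation to tetravalent palladium followed by C–O reductive elimination and hydrolysis gives the bis(2-hydroxyacetophenone) A2. A double Claisen–Schmidt condensation would follow.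
- Merits: A1 is one nucleophilic aromatic substitution away from commercial acetophenones, the core needs no protecting group, and the whole route could be about four steps against eleven here. Site selection is also favourable: the two ortho positions of ring C are equivalent, and on ring A the wanted C2 is the less hindered one.
- Weak points: the substrate is an electron-rich alkoxy diaryl ether in a strongly oxidising acid. The new ring A phenol of A2 sits para to the ether oxygen, so it is a hydroquinone monoether, the kind of ring that persulfate and high-valent palladium convert into quinones with loss of the aryloxy group. Two C–H oxidations on two electronically different rings must both go to completion.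
- Comparison: this road is clearly better in step economy. The chosen plan sets against it that every oxygen is placed by construction and that the electron-rich core never meets an oxidant after the first ring A step.

**Alternative 2: double chelation-assisted alkyne hydroacylation.** The cut is at both C(=O)–Cα bonds. The forward step uses [RhCl(cod)]2 and a bisphosphine to add both aldehyde C–H bonds of the bis-salicylaldehyde A3 across 4-ethynylphenyl acetate A4. Monovalent rhodium, held by the ortho phenoxide, inserts into the aldehyde C–H bond; syn insertion of the alkyne and reductive elimination give the E-enone. The product would be the diacetate A5 of the target.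
- Merits: full atom economy, neutral conditions, and the 2-hydroxyl groups act as directing groups. With A3 in hand the endgame would be two steps and would avoid hydroxide entirely, which is gentler than the endgame chosen here.
- Weak points: terminal aryl alkynes can give branched as well as linear enones in this reaction, and two insertions compound any leakage; decarbonylation competes. Above all, A3 contains the same diaryl ether and the same oxygenation pattern as the diketone series, so this cut leaves the central difficulty unsolved.
- Comparison: the chosen plan relies on an aldol condensation whose regiochemistry is not in question, and it builds the ether and ring C in one event.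

**Alternative 3: ring A by Dötz benzannulation.** The cut is at the ring A bonds C5–C6, C1–C2 and C2–C3. The forward step heats the aryloxy(1-methoxyvinyl)carbene pentacarbonylchromium complex A6 with the terminal alkyne A7; alkyne insertion, CO insertion and electrocyclisation give the ring A phenol A8, whose side chain is at the silyl-protected allylic alcohol level.
- Merits: like the chosen plan it brings the ether oxygen in on an acyclic carbon and joins two full halves while making a ring. Its regiochemistry (alkyne substituent next to the new hydroxyl) is probably more secure than that of a polarised cycloaddition.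
- Weak points: aryloxycarbene complexes are made indirectly and hydrolyse easily, chromium is stoichiometric, and A6 holds a chalcone alkene next to a carbene centre able to cyclopropanate acceptor alkenes. A8 is a free hydroquinone monoether prone to oxidation on decomplexation. The side chain needs desilylation and oxidation afterwards, because an ynone would not pass through the benzannulation.
- Comparison: the chosen plan offers metal-free thermal conditions, a product at the correct oxidation level, and a shorter path to the ring-forming precursor.

Key step: step 9

## Route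

Remark on the chemistry: diene 14 is drawn as the 1Z ketene acetal and cycloadduct 15 as a racemate; neither element matters because both disappear on aromatisation. Alcohol 6 is racemic and its stereocentre is removed in step 4. Compounds 3 and 5 are bought.

Step 1
Reactants: 1 4-hydroxybenzaldehyde
Product: 2 4-(methoxymethoxy)benzaldehyde
Conditions: MOMCl, K2CO3, acetone, 0 °C → rt
Reagents that add atoms: chloromethyl methyl ether, COCCl
Why: O-alkylation of the phenoxide (Williamson type); the MOM acetal withstands the ylide, Grignard reagent, MnO2 and hydroxide used later.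

Step 2
Reactants: 2 4-(methoxymethoxy)benzaldehyde; 3 (triphenylphosphoranylidene)acetaldehyde
Product: 4 (E)-3-[4-(methoxymethoxy)phenyl]prop-2-enal
Conditions: toluene, 80 °C
Reagents that add atoms: none
Why: Wittig olefination with the stabilised formyl ylide should give the E-enal; about one equivalent of ylide limits a second homologation to the dienal.

Step 3
Reactants: 4 (E)-3-[4-(methoxymethoxy)phenyl]prop-2-enal; 5 ethynylmagnesium bromide
Product: 6 (E)-1-[4-(methoxymethoxy)phenyl]pent-1-en-4-yn-3-ol (racemic)
Conditions: THF, −78 → 0 °C; aq NH4Cl
Reagents that add atoms: none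
Why: Grignard 1,2-addition of the acetylide to the aldehyde carbonyl of the enal; the carbinol centre forms racemic and is removed in step 4.

Step 4
Reactants: 6 (E)-1-[4-(methoxymethoxy)phenyl]pent-1-en-4-yn-3-ol
Product: 7 (E)-1-[4-(methoxymethoxy)phenyl]pent-1-en-4-yn-3-one
Conditions: MnO2, CH2Cl2, rt
Reagents that add atoms: none
Why: MnO2 oxidation of an alcohol that is both allylic and propargylic; the neutral heterogeneous conditions spare the MOM ether and the terminal alkyne, and the cross-conjugated ynone is kept cold and used promptly.

Step 5
Reactants: 8 paeonol
Product: 10 1-(2,5-dihydroxy-4-methoxyphenyl)ethanone, via potassium 5-acetyl-4-hydroxy-2-methoxyphenyl sulfate 9 (not isolated)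
Conditions: K2S2O8, aq KOH, 0 °C → rt; then conc. HCl, 90 °C
Reagents that add atoms: potassium peroxodisulfate, [K+].[K+].[O-]S(=O)(=O)OOS(=O)(=O)[O-]
Why: Elbs persulfate oxidation: the phenoxide attacks the peroxide oxygen through the carbon para to the phenol (C5, the only free para position), and the aryl sulfate is hydrolysed by hot acid.

Step 6
Reactants: 10 1-(2,5-dihydroxy-4-methoxyphenyl)ethanone; 11 methyl but-2-ynoate
Product: 12 methyl (E)-3-(5-acetyl-4-hydroxy-2-methoxyphenoxy)but-2-enoate
Conditions: K2CO3 (0.3 equiv), DMF, 50 °C
Reagents that add atoms: none
Why: Base-mediated oxa-Michael addition of a phenoxide to an alkynoate; the C5 oxygen is the free, more nucleophilic one while the C2 hydroxyl is hydrogen-bonded to the acetyl group, and the reversible addition should settle on the E-enoate (any but-3-enoate isomer converges on the same dienolate in step 8).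

Step 7
Reactants: 12 methyl (E)-3-(5-acetyl-4-hydroxy-2-methoxyphenoxy)but-2-enoate
Product: 13 methyl (E)-3-[5-acetyl-2-methoxy-4-(methoxymethoxy)phenoxy]but-2-enoate
Conditions: NaH (1.1 equiv), THF/DMF, 0 °C; MOMCl, 0 °C → rt
Reagents that add atoms: chloromethyl methyl ether, COCCl
Why: O-alkylation of the sodium phenoxide; full deprotonation is used because the phenol is chelated, and one equivalent of hydride leaves the far less acidic ketone and enoate C–H bonds alone.

Step 8
Reactants: 13 methyl (E)-3-[5-acetyl-2-methoxy-4-(methoxymethoxy)phenoxy]but-2-enoate
Product: 14 (1Z)-1-methoxy-3-{2-methoxy-4-(methoxymethoxy)-5-[1-(trimethylsilyloxy)ethenyl]phenoxy}-1-(trimethylsilyloxy)buta-1,3-diene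
Conditions: LiN(i-Pr)2 (2.3 equiv), TMSCl (4 equiv, present from the start), THF, −78 → 0 °C; evaporation, pentane, filtration; used crude
Reagents that add atoms: chlorotrimethylsilane, C[Si](C)(C)Cl
Why: Kinetic γ-deprotonation of a β-oxygenated crotonate (methyl syn to the ester) with O-silylation of the dienolate is the standard way to vinylketene silyl acetals; the methyl ketone is enolised and O-silylated in the same pot, so the acetyl group travels as a silyl enol ether, and trapping in situ at −78 °C keeps the lithium enolates from attacking esters or expelling aryloxide.

Step 9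
Reactants: 14 (1Z)-1-methoxy-3-{2-methoxy-4-(methoxymethoxy)-5-[1-(trimethylsilyloxy)ethenyl]phenoxy}-1-(trimethylsilyloxy)buta-1,3-diene; 7 (E)-1-[4-(methoxymethoxy)phenyl]pent-1-en-4-yn-3-one
Product: 17 (E)-1-{4-[5-acetyl-2-methoxy-4-(methoxymethoxy)phenoxy]-2-hydroxyphenyl}-3-[4-(methoxymethoxy)phenyl]prop-2-en-1-one, via cyclohexa-1,4-diene cycloadduct 15 (not isolated), via ring C trimethylsilyl ether 16 (not isolated)
Conditions: toluene, rt → 60 °C; then 0.5 M HCl, THF, 0 °C
Reagents that add atoms: none
Why: Thermal (4+2) cycloaddition of a 1-alkoxy-1-silyloxybutadiene with an acetylenic ketone, followed by aromatisation to a salicyl ketone, is a known reaction type; here the usual 3-alkoxy group is an aryloxy group. Three oxygen donors polarise the diene toward its CH2 terminus (C5 of ring C), which bonds first to the unsubstituted alkyne carbon (C6) in a normal-demand, asynchronous transition state, and the acetal carbon (C2) then bonds to the carbon next to the ketone (C1); a stepwise Michael-then-closure course would form the same two bonds. Ring C is closed as a six-membered carbocycle by this intermolecular cycloaddition, both ring bonds coming from one diene–alkyne pair. Cycloadduct 15 carries a mixed methyl silyl ketal; 1,4-elimination of methanol gives the aryl silyl ether 16, and the cold dilute acid cleaves the aryl O–Si bond and the ring A silyl enol ether and would also collapse any surviving ketal to the dienone tautomer of the same phenol. No stereocentre remains: the ketal carbon of 15 forms racemic and becomes sp2, and the E-alkene of 7 is not touched. Regioselectivity (acyl next to the new hydroxyl, ether oxygen para to the acyl group) follows from pairing the nucleophilic diene terminus with the β-carbon of the ynone. Chemoselectivity rests on the terminal ynone being a much better and less hindered dienophile than the donor-substituted styryl alkene of 7 or the ring A silyl enol ether, which needs a Lewis acid to add to an enone; residual amine from step 8 is removed under vacuum beforehand so that it cannot add to the ynone.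

Step 10
Reactants: 17 (E)-1-{4-[5-acetyl-2-methoxy-4-(methoxymethoxy)phenoxy]-2-hydroxyphenyl}-3-[4-(methoxymethoxy)phenyl]prop-2-en-1-one; 2 4-(methoxymethoxy)benzaldehyde
Product: 18 (E)-1-{2-hydroxy-4-[2-methoxy-4-(methoxymethoxy)-5-{(E)-3-[4-(methoxymethoxy)phenyl]prop-2-enoyl}phenoxy]phenyl}-3-[4-(methoxymethoxy)phenyl]prop-2-en-1-one
Conditions: KOH, EtOH/H2O, rt; aq NH4Cl
Reagents that add atoms: none
Why: Claisen–Schmidt condensation (aldol addition, then E1cB dehydration to the E-enone) at the only enolisable ketone; the ring C chalcone is deactivated as its ortho phenoxide, excess aldehyde outcompetes Michael addition of the enolate, and aldol exchange is degenerate because both arms carry the same aryl group.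

Step 11
Reactants: 18 (E)-1-{2-hydroxy-4-[2-methoxy-4-(methoxymethoxy)-5-{(E)-3-[4-(methoxymethoxy)phenyl]prop-2-enoyl}phenoxy]phenyl}-3-[4-(methoxymethoxy)phenyl]prop-2-en-1-one
Product: 19 (E)-1-{2-hydroxy-4-[4-hydroxy-5-{(E)-3-(4-hydroxyphenyl)prop-2-enoyl}-2-methoxyphenoxy]phenyl}-3-(4-hydroxyphenyl)prop-2-en-1-one
Conditions: HCl (3 M), MeOH/THF, 45 °C
Reagents that add atoms: none
Why: Acid-catalysed methanolysis of the three aryl MOM acetals; the methyl ether, the diaryl ether and the E-enones are inert to dilute protic acid, and the mild temperature limits flavanone closure.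

## Compound list

1 | 4-hydroxybenzaldehyde | O=Cc1ccc(O)cc1 | starting material
2 | 4-(methoxymethoxy)benzaldehyde | COCOc1ccc(C=O)cc1 | intermediate
3 | (triphenylphosphoranylidene)acetaldehyde | O=CC=P(c1ccccc1)(c1ccccc1)c1ccccc1 | starting material
4 | (E)-3-[4-(methoxymethoxy)phenyl]prop-2-enal | COCOc1ccc(/C=C/C=O)cc1 | intermediate
5 | ethynylmagnesium bromide | C#C[Mg]Br | starting material
6 | (E)-1-[4-(methoxymethoxy)phenyl]pent-1-en-4-yn-3-ol (racemic) | C#CC(O)/C=C/c1ccc(OCOC)cc1 | intermediate
7 | (E)-1-[4-(methoxymethoxy)phenyl]pent-1-en-4-yn-3-one | C#CC(=O)/C=C/c1ccc(OCOC)cc1 | intermediate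
8 | paeonol, 1-(2-hydroxy-4-methoxyphenyl)ethanone | CC(=O)c1ccc(OC)cc1O | starting material
9 | potassium 5-acetyl-4-hydroxy-2-methoxyphenyl sulfate | CC(=O)c1cc(OS(=O)(=O)[O-])c(OC)cc1O.[K+] | intermediate
10 | 1-(2,5-dihydroxy-4-methoxyphenyl)ethanone | CC(=O)c1cc(O)c(OC)cc1O | intermediate
11 | methyl but-2-ynoate | CC#CC(=O)OC | starting material
12 | methyl (E)-3-(5-acetyl-4-hydroxy-2-methoxyphenoxy)but-2-enoate | C/C(=C\C(=O)OC)Oc1cc(C(C)=O)c(O)cc1OC | intermediate
13 | methyl (E)-3-[5-acetyl-2-methoxy-4-(methoxymethoxy)phenoxy]but-2-enoate | C/C(=C\C(=O)OC)Oc1cc(C(C)=O)c(OCOC)cc1OC | intermediate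
14 | (1Z)-1-methoxy-3-{2-methoxy-4-(methoxymethoxy)-5-[1-(trimethylsilyloxy)ethenyl]phenoxy}-1-(trimethylsilyloxy)buta-1,3-diene | C=C(Oc1cc(C(=C)O[Si](C)(C)C)c(OCOC)cc1OC)/C=C(/OC)O[Si](C)(C)C | intermediate
15 | (E)-1-[6-methoxy-4-{2-methoxy-4-(methoxymethoxy)-5-[1-(trimethylsilyloxy)ethenyl]phenoxy}-6-(trimethylsilyloxy)cyclohexa-1,4-dien-1-yl]-3-[4-(methoxymethoxy)phenyl]prop-2-en-1-one (racemic) | COC1(O[Si](C)(C)C)C=C(Oc2cc(C(=C)O[Si](C)(C)C)c(OCOC)cc2OC)CC=C1C(=O)/C=C/c1ccc(OCOC)cc1 | intermediate
16 | (E)-1-[4-{2-methoxy-4-(methoxymethoxy)-5-[1-(trimethylsilyloxy)ethenyl]phenoxy}-2-(trimethylsilyloxy)phenyl]-3-[4-(methoxymethoxy)phenyl]prop-2-en-1-one | C[Si](C)(C)Oc1cc(Oc2cc(C(=C)O[Si](C)(C)C)c(OCOC)cc2OC)ccc1C(=O)/C=C/c1ccc(OCOC)cc1 | intermediate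
17 | (E)-1-{4-[5-acetyl-2-methoxy-4-(methoxymethoxy)phenoxy]-2-hydroxyphenyl}-3-[4-(methoxymethoxy)phenyl]prop-2-en-1-one | COCOc1ccc(/C=C/C(=O)c2ccc(Oc3cc(C(C)=O)c(OCOC)cc3OC)cc2O)cc1 | intermediate
18 | (E)-1-{2-hydroxy-4-[2-methoxy-4-(methoxymethoxy)-5-{(E)-3-[4-(methoxymethoxy)phenyl]prop-2-enoyl}phenoxy]phenyl}-3-[4-(methoxymethoxy)phenyl]prop-2-en-1-one | COCOc1ccc(/C=C/C(=O)c2ccc(Oc3cc(C(=O)/C=C/c4ccc(OCOC)cc4)c(OCOC)cc3OC)cc2O)cc1 | intermediate
19 | (E)-1-{2-hydroxy-4-[4-hydroxy-5-{(E)-3-(4-hydroxyphenyl)prop-2-enoyl}-2-methoxyphenoxy]phenyl}-3-(4-hydroxyphenyl)prop-2-en-1-one | COc1cc(O)c(C(=O)/C=C/c2ccc(O)cc2)cc1Oc1ccc(C(=O)/C=C/c2ccc(O)cc2)c(O)c1 | target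

## Step count and risks

Total: 11 steps. Longest linear sequence: 7 steps (8 to 19 through steps 5 to 11; the branch from 1 through steps 1 to 4 and 9 to 11 is equally long).

**Step 9 (key step).** Three things may go wrong:
- the diene may add to the ynone stepwise and stall after the first C–C bond, without ring closure;
- the cross-conjugated enynone may oligomerise or be attacked at its styryl position before cycloaddition is complete;
- thermal loss of trimethylsilanol instead of methanol from the mixed ketal would leave the C2 oxygen of ring C methylated (cold acid treatment before any prolonged heating is the guard against this).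

The fallback takes the ring C arm out of the dienophile. It sets out from 14, which is combined with commercial but-3-yn-2-one, a smaller and more reactive acetylenic ketone with no second acceptor site, under the conditions of step 9. The racemic cycloadduct 1-[6-methoxy-4-{2-methoxy-4-(methoxymethoxy)-5-[1-(trimethylsilyloxy)ethenyl]phenoxy}-6-(trimethylsilyloxy)cyclohexa-1,4-dien-1-yl]ethanone F1 should aromatise to the silyl ether 1-[4-{2-methoxy-4-(methoxymethoxy)-5-[1-(trimethylsilyloxy)ethenyl]phenoxy}-2-(trimethylsilyloxy)phenyl]ethanone F2, and the same cold acid work-up should give 1-{4-[5-acetyl-2-methoxy-4-(methoxymethoxy)phenoxy]-2-hydroxyphenyl}ethanone F3. A double Claisen–Schmidt condensation of F3 with 2 (KOH, EtOH) then raises both enone arms at once and comes back to the route at 18.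

**Step 8.** Deprotonation may be incomplete or unselective, with the ketone enolate attacking an ester of a second molecule before it is silylated. The lithium dienolate may expel aryloxide (reversal of the conjugate addition by way of an allenoate). The two trimethylsilyl groups may hydrolyse on handling, which would return 13. The fallback gives up the cycloaddition for this bond set and makes the ether by nucleophilic aromatic substitution, setting out from 10. Commercial 1-(4-fluoro-2-hydroxyphenyl)ethanone is protected (NaH, MOMCl) as 1-[4-fluoro-2-(methoxymethoxy)phenyl]ethanone F4. The non-chelated C5 phenoxide of 10 displaces the fluoride para to the acetyl group (K2CO3, DMSO, 110 °C, inert atmosphere) to give 1-{5-[4-acetyl-3-(methoxymethoxy)phenoxy]-2-hydroxy-4-methoxyphenyl}ethanone F5. A double Claisen–Schmidt condensation with 2 gives (E)-1-{4-[4-hydroxy-2-methoxy-5-{(E)-3-[4-(methoxymethoxy)phenyl]prop-2-enoyl}phenoxy]-2-(methoxymethoxy)phenyl}-3-[4-(methoxymethoxy)phenyl]prop-2-en-1-one F6, and the conditions of step 11 bring it back to the route at 19.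

**Step 6.** Addition may occur at both phenolic oxygens or at the chelated one, the alkynoate may isomerise to the allenoate under base with loss of regiocontrol, and the enoate may form as an E/Z mixture. The fallback removes the competition between the phenols and sets out from 10. Benzylation at the non-chelated oxygen (BnBr, K2CO3, acetone) gives 1-[5-(benzyloxy)-2-hydroxy-4-methoxyphenyl]ethanone F7. Protection of the chelated phenol (NaH, MOMCl) gives 1-[5-(benzyloxy)-4-methoxy-2-(methoxymethoxy)phenyl]ethanone F8. Hydrogenolysis (H2, Pd on carbon, EtOAc) frees the single phenol of 1-[5-hydroxy-4-methoxy-2-(methoxymethoxy)phenyl]ethanone F9. Its addition to 11 under the conditions of step 6 comes back to the route at 13, with step 7 no longer needed.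

**Step 5.** Conversion may be low, and the electron-rich phenoxide and the hydroquinone-type product may be over-oxidised by persulfate to quinonoid material. The fallback builds the acetyl group onto a ring that already holds both oxygens: commercial 2-methoxybenzene-1,4-diol is C-acetylated with acetic acid and BF3·OEt2 at 90 °C (Friedel–Crafts acylation of the Fries type). Acylation para to the methoxy group and ortho to a hydroxyl should give 10 directly. This fallback replaces 8 as the starting material and comes back to the route at 10.

## Further compounds

F1 | step 9 | 1-[6-methoxy-4-{2-methoxy-4-(methoxymethoxy)-5-[1-(trimethylsilyloxy)ethenyl]phenoxy}-6-(trimethylsilyloxy)cyclohexa-1,4-dien-1-yl]ethanone (racemic) | COC1(O[Si](C)(C)C)C=C(Oc2cc(C(=C)O[Si](C)(C)C)c(OCOC)cc2OC)CC=C1C(C)=O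
F2 | step 9 | 1-[4-{2-methoxy-4-(methoxymethoxy)-5-[1-(trimethylsilyloxy)ethenyl]phenoxy}-2-(trimethylsilyloxy)phenyl]ethanone | C[Si](C)(C)Oc1cc(Oc2cc(C(=C)O[Si](C)(C)C)c(OCOC)cc2OC)ccc1C(C)=O
F3 | step 9 | 1-{4-[5-acetyl-2-methoxy-4-(methoxymethoxy)phenoxy]-2-hydroxyphenyl}ethanone | CC(=O)c1ccc(Oc2cc(C(C)=O)c(OCOC)cc2OC)cc1O
F4 | step 8 | 1-[4-fluoro-2-(methoxymethoxy)phenyl]ethanone | CC(=O)c1ccc(F)cc1OCOC
F5 | step 8 | 1-{5-[4-acetyl-3-(methoxymethoxy)phenoxy]-2-hydroxy-4-methoxyphenyl}ethanone | CC(=O)c1ccc(Oc2cc(C(C)=O)c(O)cc2OC)cc1OCOC
F6 | step 8 | (E)-1-{4-[4-hydroxy-2-methoxy-5-{(E)-3-[4-(methoxymethoxy)phenyl]prop-2-enoyl}phenoxy]-2-(methoxymethoxy)phenyl}-3-[4-(methoxymethoxy)phenyl]prop-2-en-1-one | COCOc1ccc(/C=C/C(=O)c2ccc(Oc3cc(C(=O)/C=C/c4ccc(OCOC)cc4)c(O)cc3OC)cc2OCOC)cc1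
F7 | step 6 | 1-[5-(benzyloxy)-2-hydroxy-4-methoxyphenyl]ethanone | CC(=O)c1cc(OCc2ccccc2)c(OC)cc1O
F8 | step 6 | 1-[5-(benzyloxy)-4-methoxy-2-(methoxymethoxy)phenyl]ethanone | CC(=O)c1cc(OCc2ccccc2)c(OC)cc1OCOC
F9 | step 6 | 1-[5-hydroxy-4-methoxy-2-(methoxymethoxy)phenyl]ethanone | CC(=O)c1cc(O)c(OC)cc1OCOC
F0 | step 5 | none | none
A1 | alternative 1 | 1-[3-(4-acetylphenoxy)-4-methoxyphenyl]ethanone | CC(=O)c1ccc(Oc2cc(C(C)=O)ccc2OC)cc1
A2 | alternative 1 | 1-[5-(4-acetyl-3-hydroxyphenoxy)-2-hydroxy-4-methoxyphenyl]ethanone | CC(=O)c1cc(Oc2ccc(C(C)=O)c(O)c2)c(OC)cc1O
A3 | alternative 2 | 5-(4-formyl-3-hydroxyphenoxy)-2-hydroxy-4-methoxybenzaldehyde | O=Cc1cc(Oc2ccc(C=O)c(O)c2)c(OC)cc1O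
A4 | alternative 2 | 4-ethynylphenyl acetate | CC(=O)Oc1ccc(C#C)cc1
A5 | alternative 2 | diacetate of the target at the ring B and ring D phenols | COc1cc(O)c(C(=O)/C=C/c2ccc(OC(C)=O)cc2)cc1Oc1ccc(C(=O)/C=C/c2ccc(OC(C)=O)cc2)c(O)c1
A6 | alternative 3 | pentacarbonyl{(1-methoxyethenyl)[3-(methoxymethoxy)-4-{(E)-3-[4-(methoxymethoxy)phenyl]prop-2-enoyl}phenoxy]methylidene}chromium | C=C(OC)C(Oc1ccc(C(=O)/C=C/c2ccc(OCOC)cc2)c(OCOC)c1)=[Cr](=C=O)(=C=O)(=C=O)(=C=O)=C=O
A7 | alternative 3 | tert-butyl{[(E)-1-[4-(methoxymethoxy)phenyl]pent-1-en-4-yn-3-yl]oxy}dimethylsilane (racemic) | C#CC(O[Si](C)(C)C(C)(C)C)/C=C/c1ccc(OCOC)cc1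
A8 | alternative 3 | ring A phenol with the ring A side chain as the silyl-protected allylic alcohol and ring C as the MOM-protected chalcone | COc1cc(O)c(C(O[Si](C)(C)C(C)(C)C)/C=C/c2ccc(OCOC)cc2)cc1Oc1ccc(C(=O)/C=C/c2ccc(OCOC)cc2)c(OCOC)c1
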